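Plan
1. Retrosynthesis: cut C5=C6 (ring-closing metathesis of ring B). Next remove the lactone C19–O bond and the C7/C8 oxygens (syn-dihydroxylation of a C7=C8 alkene), then cut C8–C9 (alkenyllithium + carbonyl C9) and C3–C4 (radical methallylation). Re-join C11 to C14 (reverse of an oxidative C–C scission), and last cut C10–C11 and C1–C14 together.
2. Enabling feature: in ring A (C1, C10, C11, C12, C13, C14) the carbinol carbons C11 and C14 stand 1,4, so they can be the two ends of one cleaved σ-bond, and C11–C12–C13–C14 can arrive as a cyclobutene enol ether. C1 and C10 are vicinal and carry C2–O and C9, so they are the alkene of a butenolide C9(=O)–O–C2.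
3. Helpers: the tether C3–O–Si(i-Pr)2–O–C14 (removed in step 8), the bond C11–C14 (cleaved in step 11) and the lactone C2–O–C9 (opened in step 20).
4. Forward order of rings: butenolide, bicyclo[2.2.0]hexane (step 7), ring A (step 11), γ-lactone ring C (step 25), ten-membered ring B (step 30).
5. Stereochemistry: C2 comes from methyl (S)-2,2-dimethyl-1,3-dioxolane-4-carboxylate and C17 from methyl (S)-3-hydroxy-2-methylpropanoate. C1 is set by the tether (attack syn to C3), C11 and C14 by the convex face of the cis-fused lactone, and C10 by equilibration. C9 follows from a C11–OH-directed syn reduction, and C7/C8 from a C9–OH-directed syn-dihydroxylation of a geometrically defined alkene. C5=C6 becomes ring-cis through ring strain.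

Key step: step 7

Assumption: locants C1–C20 are the customary briarane locants. Ring A = C1, C10–C14. Ring B = C1–C10. Ring C = C7, C8, C17, C19, O. C15, C16, C18 and C20 are the methyl groups on C1, C5, C17 and C11.

Step 1
Reactants: 1 methyl (S)-2,2-dimethyl-1,3-dioxolane-4-carboxylate
Product: 3 (S)-1-(2,2-dimethyl-1,3-dioxolan-4-yl)ethan-1-one, via Weinreb amide 2 (not isolated)
Conditions: MeNH(OMe)·HCl, i-PrMgCl, THF, −20 °C; then MeMgBr, 0 °C
Reagents that add atoms: N,O-dimethylhydroxylamine hydrochloride CNOC.Cl (atoms in 2 only); methylmagnesium bromide C[Mg]Br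
Why: Weinreb ketone synthesis, in which the magnesium chelate of 2 stops the addition at the ketone level and the α-alkoxy stereocenter (future C2) is not enolised at low temperature.

Step 2
Reactants: 3 (S)-1-(2,2-dimethyl-1,3-dioxolan-4-yl)ethan-1-one
Product: 4 methyl (Z)-3-[(4R)-2,2-dimethyl-1,3-dioxolan-4-yl]but-2-enoate
Conditions: (CF3CH2O)2P(O)CH2CO2Me, KN(SiMe3)2, 18-crown-6, THF, −78 °C
Reagents that add atoms: methyl bis(2,2,2-trifluoroethyl)phosphonoacetate COC(=O)CP(=O)(OCC(F)(F)F)OCC(F)(F)F
Why: Still–Gennari olefination, which the electrophilic α-alkoxy methyl ketone should undergo under kinetic control to give the Z-enoate, with ester and carbinol carbon cis as lactonisation needs.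

Step 3
Reactants: 4 methyl (Z)-3-[(4R)-2,2-dimethyl-1,3-dioxolan-4-yl]but-2-enoate
Product: 6 (R)-5-(hydroxymethyl)-4-methylfuran-2(5H)-one, via dihydroxy enoate 5 (not isolated)
Conditions: 1 M HCl, THF, 25 °C
Reagents that add atoms: none
Why: Acid-catalysed acetonide hydrolysis followed by spontaneous lactonisation of the Z-γ-hydroxy enoate, which leaves C2 untouched and frees the C3 hydroxyl for the tether.

Step 4
Reactants: 7 2-methylcyclobutan-1-one (racemic)
Product: 8 1-methyl-2-(trimethylsilyloxy)cyclobut-1-ene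
Conditions: Me3SiCl, NaI, Et3N, MeCN, 25 °C
Reagents that add atoms: chlorotrimethylsilane C[Si](C)(C)Cl
Why: Silyl enol ether formation under equilibrating conditions (Me3SiI made in situ) should favour the more substituted enol ether, and the stereocenter of 7 is erased.

Step 5
Reactants: 8 1-methyl-2-(trimethylsilyloxy)cyclobut-1-ene
Product: 10 chloro(diisopropyl)[(2-methylcyclobut-1-en-1-yl)oxy]silane, via lithium enolate 9 (not isolated)
Conditions: MeLi, THF, 0 °C; then added to i-Pr2SiCl2 (3 equiv), −78 to 25 °C; volatiles removed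
Reagents that add atoms: methyllithium [Li]C (lithium in 9 only); dichlorodiisopropylsilane CC(C)[Si](Cl)(Cl)C(C)C
Why: Regiospecific enolate generation from a silyl enol ether with MeLi and O-silylation, in which inverse addition to excess dichlorosilane stops at the monochloride.

Step 6
Reactants: 6 (R)-5-(hydroxymethyl)-4-methylfuran-2(5H)-one; 10 chloro(diisopropyl)[(2-methylcyclobut-1-en-1-yl)oxy]silane
Product: 11 (R)-5-({diisopropyl[(2-methylcyclobut-1-en-1-yl)oxy]silyl}oxymethyl)-4-methylfuran-2(5H)-one
Conditions: imidazole, CH2Cl2, 0 to 25 °C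
Reagents that add atoms: none
Why: Silyl ether (silaketal) formation, in which the weak base spares the acidic γ-proton at C2 of the butenolide, so the stereocenter is kept.

Step 7
Reactants: 11 (R)-5-({diisopropyl[(2-methylcyclobut-1-en-1-yl)oxy]silyl}oxymethyl)-4-methylfuran-2(5H)-one
Product: 12 tetracyclic photoadduct (γ-lactone C9(=O)–O–C2 cis-fused to the bicyclo[2.2.0]hexane C1/C10/C11/C12/C13/C14 whose central bond is C11–C14; cis-anti-cis; bridge C3–O–Si(i-Pr)2–O–C14; C11 and C14 on the lactone face that bears C3)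
Conditions: hν (medium-pressure Hg lamp, quartz well), degassed MeCN (3 mM), −20 °C
Reagents that add atoms: none
Why: The excited butenolide (C9=O, C10=C1) crosses to its triplet and adds stepwise through a 1,4-biradical to the tethered electron-rich cyclobutene C11=C14, so that C1–C14 and C10–C11 form in one photochemical operation; the closest known reaction types are the silicon-tethered intramolecular enone–alkene [2+2] photocycloaddition and the addition of 2(5H)-furanones or cyclic enones to cyclobutenes that gives bicyclo[2.2.0]hexanes. Two rings close: the central cyclobutane C1–C10–C11–C14 (formal [2+2], cis on the lactone because a five-membered enone cannot give a trans fusion, cis on the cyclobutene by ring constraint) and the seven-membered 1,3-dioxa-2-silepane C1–C2–C3–O–Si–O–C14 (straight, 7-exo closure onto the cyclobutene). C1 (quaternary, kept to the end) and C10 are set by the face of the butenolide, and the tether fixes this face because it starts at C3 on C2 and reaches only the face syn to C3, which is the face the target needs and the opposite of the anti attack of an untethered alkene. C11 and C14 follow from the exo approach of the cyclobutene (its CH2CH2 bridge turned away from the lactone), but both are erased in step 11, so exo and endo adducts converge. The selectivity that matters is regiochemistry (C14 to C1, not to C10), and it is secured twice, by the short tether and by the innate head-to-tail preference that joins the donor-bearing alkene carbon to the β-carbon of the enone. The strain stored across the temporary C11–C14 bond later drives the opening to ring A.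

Step 8
Reactants: 12 tetracyclic photoadduct
Product: 13 ladderane diol lactone (free C3–OH; tertiary cyclobutanol C14–OH)
Conditions: HF·pyridine, THF, 0 °C
Reagents that add atoms: none
Why: Fluoride-mediated Si–O cleavage removes the tether under mildly acidic conditions, which avoids alkoxide-induced opening of the strained cyclobutanol.

Step 9
Reactants: 13 ladderane diol lactone
Product: 14 C3 iodide of 13
Conditions: I2, PPh3, imidazole, CH2Cl2, 0 °C
Reagents that add atoms: iodine II
Why: Appel reaction, in which only the primary C3 alcohol can be displaced and the tertiary C14 alcohol stays.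

Step 10
Reactants: 14 C3 iodide
Product: 15 cyclobutanol lactone carrying the chain C3H2–C4H2–C5(CH3)=CH2 on C2
Conditions: tributyl(2-methylallyl)stannane, Et3B, air, toluene, 25 °C
Reagents that add atoms: tributyl(2-methylallyl)stannane CCCC[Sn](CCCC)(CCCC)CC(C)=C
Why: Keck radical allylation forms C3–C4 under neutral conditions at room temperature, which lactone, free alcohol and strained ladderane should all tolerate.

Step 11
Reactants: 15 methallylated cyclobutanol lactone
Product: 17 cis-fused keto lactone of ring A (C14 ketone; C11 tertiary alcohol on the face of C15), via keto hydroperoxide 16 (not isolated)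
Conditions: Co(acac)2 (10 mol %), O2 (1 atm), MeCN, 25 °C; then PPh3, 0 °C
Reagents that add atoms: dioxygen O=O
Why: Cobalt-catalysed aerobic ring opening of a cyclobutanol, in which the C14 alkoxy radical should cleave C11–C14 (the only β-bond whose scission frees both four-membered rings and leaves a tertiary radical), O2 should take the C11 radical on the convex face of the cis-fused lactone anti to C9 and so set C11, and PPh3 reduces the hydroperoxide.

Step 12
Reactants: 17 keto lactone
Product: 18 11,14-diol lactone (C14–OH on the face of C2)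
Conditions: LiBH(s-Bu)3, THF, −78 °C; aq. NH4Cl
Reagents that add atoms: none
Why: Ketone reduction with a bulky borohydride, in which hydride should come from the convex face (equatorial attack, the axial path being blocked by C9 on C10) and so set C14 with its hydroxyl syn to C2.

Step 13
Reactants: 18 11,14-diol lactone
Product: 20 lactone bearing 14-O-SiMe2t-Bu plus 11-O-SiMe3 ethers, via mono-silyl ether 19 (not isolated)
Conditions: t-BuMe2SiOTf (1.1 equiv), 2,6-lutidine, CH2Cl2, −78 to 0 °C; then Me3SiOTf, 0 °C
Reagents that add atoms: tert-butyldimethylsilyl triflate CC(C)(C)[Si](C)(C)OS(=O)(=O)C(F)(F)F; trimethylsilyl triflate C[Si](C)(C)OS(=O)(=O)C(F)(F)F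
Why: Sequential silyl ether formation, in which the secondary alcohol takes the bulky group first and the tertiary one takes a small group that can later be removed on its own.

Step 14
Reactants: 21 methyl (S)-3-hydroxy-2-methylpropanoate
Product: 22 methyl (S)-3-(tert-butyldimethylsilyloxy)-2-methylpropanoate
Conditions: t-BuMe2SiCl, imidazole, DMF, 25 °C
Reagents that add atoms: tert-butyldimethylsilyl chloride CC(C)(C)[Si](C)(C)Cl
Why: Standard silyl protection of the future C19 hydroxyl, with the C17 stereocenter bought in.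

Step 15
Reactants: 22 methyl (S)-3-(tert-butyldimethylsilyloxy)-2-methylpropanoate
Product: 23 (S)-3-(tert-butyldimethylsilyloxy)-2-methylpropanal
Conditions: i-Bu2AlH, CH2Cl2, −78 °C
Reagents that add atoms: none
Why: Partial ester reduction, in which the aluminium hemiacetal is stable at low temperature and the aldehyde (future C8) is used at once to avoid epimerisation at C17.

Step 16
Reactants: 23 (S)-3-(tert-butyldimethylsilyloxy)-2-methylpropanal
Product: 24 (R)-tert-butyl[(4,4-dibromo-2-methylbut-3-en-1-yl)oxy]dimethylsilane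
Conditions: CBr4, PPh3, CH2Cl2, 0 °C
Reagents that add atoms: carbon tetrabromide BrC(Br)(Br)Br
Why: First stage of the Corey–Fuchs alkyne synthesis, which adds C7 under non-basic conditions.

Step 17
Reactants: 24 (R)-tert-butyl[(4,4-dibromo-2-methylbut-3-en-1-yl)oxy]dimethylsilane
Product: 26 (R)-5-(tert-butyldimethylsilyloxy)-4-methylpent-2-yn-1-ol, via lithium acetylide 25 (not isolated)
Conditions: n-BuLi (2.1 equiv), THF, −78 °C; then (CH2O)n, −78 to 25 °C
Reagents that add atoms: n-butyllithium [Li]CCCC (lithium in 25 only); formaldehyde (from paraformaldehyde) C=O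
Why: Second stage of the Corey–Fuchs sequence with trapping of the acetylide by formaldehyde, which adds C6 as a propargylic alcohol.

Step 18
Reactants: 26 (R)-5-(tert-butyldimethylsilyloxy)-4-methylpent-2-yn-1-ol
Product: 28 (S,Z)-5-(tert-butyldimethylsilyloxy)-3-iodo-4-methylpent-2-en-1-ol, via cyclic vinylalanate 27 (not isolated)
Conditions: NaAlH2(OCH2CH2OMe)2, THF, 0 to 25 °C; then I2, −78 °C
Reagents that add atoms: sodium bis(2-methoxyethoxy)aluminium dihydride [Na+].COCCO[AlH2-]OCCOC (atoms in 27 only); iodine II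
Why: Alkoxide-directed trans-hydroalumination of a propargylic alcohol and iodinolysis with retention place iodine on C8 cis to C6, which fixes the C7=C8 geometry.

Step 19
Reactants: 28 (S,Z)-5-(tert-butyldimethylsilyloxy)-3-iodo-4-methylpent-2-en-1-ol
Product: 29 tert-butyldiphenylsilyl ether of 28 (C6–O–SiPh2t-Bu; C19–O–SiMe2t-Bu)
Conditions: t-BuPh2SiCl, imidazole, CH2Cl2, 25 °C
Reagents that add atoms: tert-butyldiphenylsilyl chloride CC(C)(C)[Si](Cl)(c1ccccc1)c1ccccc1
Why: Silyl protection with a group that outlasts the acid methanolysis of step 22, so that C19–OH and C6–OH can be freed at different times.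

Step 20
Reactants: 20 bis-silylated lactone; 29 alkenyl iodide
Product: 31 C2-hydroxy C9 enone (C9 still cis to C2 on ring A; C9 cis to C6 on C8=C7), via alkenyllithium 30 (not isolated)
Conditions: 29, t-BuLi (2 equiv), Et2O, −78 °C; then 20, −78 to −40 °C; aq. NH4Cl
Reagents that add atoms: tert-butyllithium [Li]C(C)(C)C (lithium in 30 only)
Why: Iodine–lithium exchange with retention and addition of the alkenyllithium to the γ-lactone form C8–C9, and the lithium hemiketal should survive until work-up, so the reaction stops at the ketone.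

Step 21
Reactants: 31 C2-hydroxy C9 enone
Product: 33 C2 acetate of the C10-epimerised enone (C9 trans to C2 on ring A), via C10-epimerised hydroxy enone 32 (not isolated)
Conditions: DBU (0.5 equiv), toluene, 40 °C; then Ac2O, DMAP, Et3N, 25 °C
Reagents that add atoms: acetic anhydride CC(=O)OC(C)=O
Why: Base-mediated epimerisation α to the ketone followed by esterification, in which the C9 acyl group, with C11 and C14 in place, should leave the axial site syn to the C14 silyloxy group for the equatorial one (C10 set under thermodynamic control), and acetylation traps the open C2 alcohol.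

Step 22
Reactants: 33 C2 acetate
Product: 34 enone with free C11–OH and C19–OH
Conditions: camphorsulfonic acid (cat.), MeOH/CH2Cl2, 0 °C
Reagents that add atoms: none
Why: Acid-catalysed methanolysis removes the tertiary SiMe3 and the primary SiMe2t-Bu ethers, while the hindered secondary C14 ether and the SiPh2t-Bu ether should stay.

Step 23
Reactants: 34 enone diol
Product: 35 (9S)-allylic alcohol (C9–OH syn to C11–OH)
Conditions: Et2BOMe, NaBH4, THF/MeOH, −78 °C; MeOH co-evaporation
Reagents that add atoms: none
Why: Narasaka–Prasad reduction, in which boron ties C11–O to C9=O in a six-membered chelate whose face toward C1/C2 is blocked, so external hydride gives the 1,3-syn diol and sets C9.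

Step 24
Reactants: 35 allylic alcohol
Product: 37 7,8,9,11,19-pentaol (C7–OH and C8–OH syn to each other; C8–OH syn to C9–OH), via osmate ester 36 (not isolated)
Conditions: OsO4 (1.0 equiv), TMEDA, CH2Cl2, −78 °C; then ethane-1,2-diamine, 25 °C
Reagents that add atoms: osmium tetroxide O=[Os](=O)(=O)=O; TMEDA CN(C)CCN(C)C (atoms in 36 only)
Why: Hydrogen-bond-directed dihydroxylation with OsO4·TMEDA, in which C9–OH, held by allylic 1,3-strain against C6, should guide the reagent to its own face (also the face away from ring A) and to this alkene rather than the remote C5 alkene, while syn addition to the defined geometry sets C7 and C8 together.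

Step 25
Reactants: 37 pentaol
Product: 39 γ-lactone C19(=O)–O–C7 (ring C) with free C8–OH and C9–OH, via lactol 38 (not isolated)
Conditions: TEMPO (cat.), PhI(OAc)2, CH2Cl2, 25 °C
Reagents that add atoms: none
Why: TEMPO-catalysed oxidative lactonisation of a 1,4-diol, in which only the primary C19 alcohol is oxidised, the aldehyde should be caught by the less hindered C7–OH rather than by C9–OH (flanked by C8 and C10), and the lactol is oxidised on.

Step 26
Reactants: 39 hydroxy lactone
Product: 40 2,9-diacetate
Conditions: Ac2O, DMAP, Et3N, CH2Cl2, 25 °C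
Reagents that add atoms: acetic anhydride CC(=O)OC(C)=O
Why: DMAP-catalysed esterification of the only free secondary alcohol, with the tertiary C8 and C11 alcohols expected to stay free.

Step 27
Reactants: 40 2,9-diacetate
Product: 41 tetraol diacetate (free C6–OH, C8–OH, C11–OH, C14–OH)
Conditions: HF·pyridine, THF, 0 to 25 °C
Reagents that add atoms: none
Why: Fluoride-mediated desilylation under mildly acidic conditions, chosen to avoid base-induced acetyl migration from C2–O to C14–O.

Step 28
Reactants: 41 tetraol diacetate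
Product: 42 C6 aldehyde
Conditions: TEMPO (cat.), PhI(OAc)2, CH2Cl2, 0 °C
Reagents that add atoms: none
Why: TEMPO-catalysed oxidation is selective for the primary alcohol and should leave the hindered axial C14–OH untouched.

Step 29
Reactants: 42 C6 aldehyde
Product: 43 seco-diene (C7–C6H=CH2 and C4–C5(CH3)=CH2)
Conditions: Zn, CH2I2, Ti(Oi-Pr)4, THF, 25 °C
Reagents that add atoms: diiodomethane ICI
Why: Takai–Lombardo methylenation is aldehyde-selective and non-basic, so the α-acyloxy β-hydroxy aldehyde should escape epimerisation at C7, retro-aldol cleavage and acetyl migration.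

Step 30
Reactants: 43 seco-diene
Product: 44 target
Conditions: second-generation Hoveyda–Grubbs catalyst (10 mol %), toluene (0.5 mM), 80 °C, argon sparge
Reagents that add atoms: none
Why: Ring-closing metathesis, in which the catalyst loads on the monosubstituted C6 vinyl group and closes on the 1,1-disubstituted C5 alkene, and under reversible conditions the ten-membered ring should take the less strained ring-cis (Z) geometry.

Compound list
1 | methyl (S)-2,2-dimethyl-1,3-dioxolane-4-carboxylate | COC(=O)[C@@H]1COC(C)(C)O1 | starting material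
2 | (S)-N-methoxy-N,2,2-trimethyl-1,3-dioxolane-4-carboxamide | CON(C)C(=O)[C@@H]1COC(C)(C)O1 | intermediate
3 | (S)-1-(2,2-dimethyl-1,3-dioxolan-4-yl)ethan-1-one | CC(=O)[C@@H]1COC(C)(C)O1 | intermediate
4 | methyl (Z)-3-[(4R)-2,2-dimethyl-1,3-dioxolan-4-yl]but-2-enoate | COC(=O)/C=C(C)\[C@@H]1COC(C)(C)O1 | intermediate
5 | methyl (Z,4R)-4,5-dihydroxy-3-methylpent-2-enoate | COC(=O)/C=C(C)\[C@@H](O)CO | intermediate
6 | (R)-5-(hydroxymethyl)-4-methylfuran-2(5H)-one | O=C1C=C(C)[C@H](CO)O1 | intermediate
7 | 2-methylcyclobutan-1-one (racemic) | CC1CCC1=O | starting material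
8 | 1-methyl-2-(trimethylsilyloxy)cyclobut-1-ene | CC1=C(O[Si](C)(C)C)CC1 | intermediate
9 | lithium 2-methylcyclobut-1-en-1-olate | CC1=C([O-])CC1.[Li+] | intermediate
10 | chloro(diisopropyl)[(2-methylcyclobut-1-en-1-yl)oxy]silane | CC1=C(O[Si](Cl)(C(C)C)C(C)C)CC1 | intermediate
11 | silaketal-tethered butenolide–cyclobutene | O=C1C=C(C)[C@H](CO[Si](C(C)C)(C(C)C)OC2=C(C)CC2)O1 | intermediate
12 | tetracyclic photoadduct (cis-anti-cis; C11–C14 central bond; silaketal bridge) | O=C1O[C@H]2CO[Si](C(C)C)(C(C)C)O[C@@]34CC[C@]3(C)[C@@H]1[C@@]24C | intermediate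
13 | ladderane diol lactone | O=C1O[C@@H](CO)[C@]2(C)[C@H]1[C@@]3(C)CC[C@@]23O | intermediate
14 | C3 iodide | O=C1O[C@@H](CI)[C@]2(C)[C@H]1[C@@]3(C)CC[C@@]23O | intermediate
15 | methallylated cyclobutanol lactone | O=C1O[C@@H](CCC(C)=C)[C@]2(C)[C@H]1[C@@]3(C)CC[C@@]23O | intermediate
16 | C11 hydroperoxy C14 keto lactone | O=C1O[C@@H](CCC(C)=C)[C@]2(C)[C@H]1[C@@](C)(OO)CCC2=O | intermediate
17 | C11 hydroxy C14 keto lactone | O=C1O[C@@H](CCC(C)=C)[C@]2(C)[C@H]1[C@@](C)(O)CCC2=O | intermediate
18 | 11,14-diol lactone | O=C1O[C@@H](CCC(C)=C)[C@]2(C)[C@H]1[C@@](C)(O)CC[C@@H]2O | intermediate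
19 | 14-O-tert-butyldimethylsilyl ether of 18 | O=C1O[C@@H](CCC(C)=C)[C@]2(C)[C@H]1[C@@](C)(O)CC[C@@H]2O[Si](C)(C)C(C)(C)C | intermediate
20 | 14-O-tert-butyldimethylsilyl 11-O-trimethylsilyl lactone | O=C1O[C@@H](CCC(C)=C)[C@]2(C)[C@H]1[C@@](C)(O[Si](C)(C)C)CC[C@@H]2O[Si](C)(C)C(C)(C)C | intermediate
21 | methyl (S)-3-hydroxy-2-methylpropanoate | COC(=O)[C@@H](C)CO | starting material
22 | methyl (S)-3-(tert-butyldimethylsilyloxy)-2-methylpropanoate | COC(=O)[C@@H](C)CO[Si](C)(C)C(C)(C)C | intermediate
23 | (S)-3-(tert-butyldimethylsilyloxy)-2-methylpropanal | O=C[C@@H](C)CO[Si](C)(C)C(C)(C)C | intermediate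
24 | (R)-tert-butyl[(4,4-dibromo-2-methylbut-3-en-1-yl)oxy]dimethylsilane | BrC(Br)=C[C@@H](C)CO[Si](C)(C)C(C)(C)C | intermediate
25 | lithium acetylide from 24 | [Li]C#C[C@@H](C)CO[Si](C)(C)C(C)(C)C | intermediate
26 | (R)-5-(tert-butyldimethylsilyloxy)-4-methylpent-2-yn-1-ol | OCC#C[C@@H](C)CO[Si](C)(C)C(C)(C)C | intermediate
27 | sodium salt of the cyclic vinylalanate (ring Al–O–C6–C7=C8) | COCCO[Al-]1(OCCOC)OCC=C1[C@@H](C)CO[Si](C)(C)C(C)(C)C.[Na+] | intermediate
28 | (S,Z)-5-(tert-butyldimethylsilyloxy)-3-iodo-4-methylpent-2-en-1-ol | OC/C=C(\I)[C@@H](C)CO[Si](C)(C)C(C)(C)C | intermediate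
29 | tert-butyldiphenylsilyl ether of 28 | CC(C)(C)[Si](c1ccccc1)(c1ccccc1)OC/C=C(\I)[C@@H](C)CO[Si](C)(C)C(C)(C)C | intermediate
30 | alkenyllithium from 29 | CC(C)(C)[Si](c1ccccc1)(c1ccccc1)OC/C=C(\[Li])[C@@H](C)CO[Si](C)(C)C(C)(C)C | intermediate
31 | C2-hydroxy C9 enone, C9 cis to C2 | C=C(C)CC[C@H](O)[C@@]1(C)[C@@H](O[Si](C)(C)C(C)(C)C)CC[C@](C)(O[Si](C)(C)C)[C@H]1C(=O)/C(=C\CO[Si](c1ccccc1)(c1ccccc1)C(C)(C)C)[C@@H](C)CO[Si](C)(C)C(C)(C)C | intermediate
32 | C2-hydroxy C9 enone, C9 trans to C2 | C=C(C)CC[C@H](O)[C@@]1(C)[C@@H](O[Si](C)(C)C(C)(C)C)CC[C@](C)(O[Si](C)(C)C)[C@@H]1C(=O)/C(=C\CO[Si](c1ccccc1)(c1ccccc1)C(C)(C)C)[C@@H](C)CO[Si](C)(C)C(C)(C)C | intermediate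
33 | C2 acetate of 32 | C=C(C)CC[C@H](OC(C)=O)[C@@]1(C)[C@@H](O[Si](C)(C)C(C)(C)C)CC[C@](C)(O[Si](C)(C)C)[C@@H]1C(=O)/C(=C\CO[Si](c1ccccc1)(c1ccccc1)C(C)(C)C)[C@@H](C)CO[Si](C)(C)C(C)(C)C | intermediate
34 | enone with free C11–OH and C19–OH | C=C(C)CC[C@H](OC(C)=O)[C@@]1(C)[C@@H](O[Si](C)(C)C(C)(C)C)CC[C@](C)(O)[C@@H]1C(=O)/C(=C\CO[Si](c1ccccc1)(c1ccccc1)C(C)(C)C)[C@@H](C)CO | intermediate
35 | (9S)-allylic alcohol | C=C(C)CC[C@H](OC(C)=O)[C@@]1(C)[C@@H](O[Si](C)(C)C(C)(C)C)CC[C@](C)(O)[C@@H]1[C@H](O)/C(=C\CO[Si](c1ccccc1)(c1ccccc1)C(C)(C)C)[C@@H](C)CO | intermediate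
36 | C7,C8 osmate ester (hexavalent osmium), TMEDA adduct | C=C(C)CC[C@H](OC(C)=O)[C@@]1(C)[C@@H](O[Si](C)(C)C(C)(C)C)CC[C@](C)(O)[C@@H]1[C@H](O)[C@]2(O[Os](=O)(=O)O[C@H]2CO[Si](c3ccccc3)(c3ccccc3)C(C)(C)C)[C@@H](C)CO.CN(C)CCN(C)C | intermediate
37 | 7,8,9,11,19-pentaol | C=C(C)CC[C@H](OC(C)=O)[C@@]1(C)[C@@H](O[Si](C)(C)C(C)(C)C)CC[C@](C)(O)[C@@H]1[C@H](O)[C@@](O)([C@@H](O)CO[Si](c1ccccc1)(c1ccccc1)C(C)(C)C)[C@@H](C)CO | intermediate
38 | C19 lactol on C7–O (anomers) | C=C(C)CC[C@H](OC(C)=O)[C@@]1(C)[C@@H](O[Si](C)(C)C(C)(C)C)CC[C@](C)(O)[C@@H]1[C@H](O)[C@]2(O)[C@@H](C)C(O)O[C@H]2CO[Si](c3ccccc3)(c3ccccc3)C(C)(C)C | intermediate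
39 | γ-lactone with free C8–OH and C9–OH | C=C(C)CC[C@H](OC(C)=O)[C@@]1(C)[C@@H](O[Si](C)(C)C(C)(C)C)CC[C@](C)(O)[C@@H]1[C@H](O)[C@]2(O)[C@@H](C)C(=O)O[C@H]2CO[Si](c3ccccc3)(c3ccccc3)C(C)(C)C | intermediate
40 | 2,9-diacetate | C=C(C)CC[C@H](OC(C)=O)[C@@]1(C)[C@@H](O[Si](C)(C)C(C)(C)C)CC[C@](C)(O)[C@@H]1[C@H](OC(C)=O)[C@]2(O)[C@@H](C)C(=O)O[C@H]2CO[Si](c3ccccc3)(c3ccccc3)C(C)(C)C | intermediate
41 | tetraol diacetate | C=C(C)CC[C@H](OC(C)=O)[C@@]1(C)[C@@H](O)CC[C@](C)(O)[C@@H]1[C@H](OC(C)=O)[C@]2(O)[C@@H](C)C(=O)O[C@H]2CO | intermediate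
42 | C6 aldehyde | C=C(C)CC[C@H](OC(C)=O)[C@@]1(C)[C@@H](O)CC[C@](C)(O)[C@@H]1[C@H](OC(C)=O)[C@]2(O)[C@@H](C)C(=O)O[C@H]2C=O | intermediate
43 | seco-diene | C=C(C)CC[C@H](OC(C)=O)[C@@]1(C)[C@@H](O)CC[C@](C)(O)[C@@H]1[C@H](OC(C)=O)[C@]2(O)[C@@H](C)C(=O)O[C@H]2C=C | intermediate
44 | target | CC(=O)O[C@H]1CC/C(C)=C\[C@@H]2OC(=O)[C@H](C)[C@@]2(O)[C@@H](OC(C)=O)[C@@H]2[C@]1(C)[C@@H](O)CC[C@]2(C)O | target

Total step count: 30. Longest linear sequence: 22 steps (steps 1–3, 6–13 and 20–30, from 1 to 44).

Steps most likely to fail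

Step 11. What may go wrong is unselective capture of O2 on the two faces of the planar C11 radical, because the capture has a very early transition state. The fallback delivers the oxygen by a polar route. It sets out from 17, taken on as its mixture of C11 epimers, and comes back at 17 as one epimer.
- The mixture is mesylated (MsCl, Et3N, CH2Cl2) to the tertiary mesylate F1.
- With DBU, F1 loses methanesulfonic acid by an E1cB path through the acidic C10–H and gives the C10=C11 unsaturated keto lactone F2.
- Nucleophilic epoxidation (t-BuOOH, DBU) touches only the electron-poor alkene. It passes a late, sterically demanding transition state and should place oxygen on the convex face, giving the 10,11-epoxy keto lactone F3.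
- SmI2 (THF/MeOH, −78 °C) cleaves the Cα–O bond. The enolate is protonated at C10 in the only way the five-membered lactone allows.

Step 21. What may go wrong is slow deprotonation of the hindered C10–H, which allows β-elimination of the C11 silyloxy group or isomerisation of the enone to compete. The fallback moves the epimerisation to the aldehyde level and also relieves the hindered lactone addition of step 20. It sets out from 20 and comes back at 32.
- i-Bu2AlH (CH2Cl2, −78 °C) reduces 20 to the cis-fused lactol F4.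
- A catalytic amine base (DBU, toluene, 25 °C) equilibrates F4 through the open aldehyde, whose α-proton is far more acidic, to the C10-epimerised hydroxy aldehyde F5.
- Excess 30 adds to the aldehyde to give the allylic diol F6. Its C9 epimers are of no consequence.
- MnO2 (CH2Cl2) oxidises only the allylic alcohol, giving 32, which is acetylated as in step 21.

Step 30. What may go wrong is sluggish loading of the catalyst on the hindered, oxygen-flanked C6 vinyl group, so that oligomerisation through the C5 alkene overtakes ring closure. The fallback is a relay ring-closing metathesis. It sets out from 42 and comes back at 44.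
- A Takai–Utimoto alkylidenation of 42 (6,6-diiodohex-1-ene, CrCl2, THF; non-basic) gives the relay triene F7.
- The second-generation Hoveyda–Grubbs catalyst loads on the unhindered terminal alkene of F7.
- Expulsion of cyclopentene places ruthenium directly on C6, from where only the intramolecular closure onto C5 is open.

Further compounds
F1 | step 11 | C11 mesylate of 17 (C11 epimers) | O=C1O[C@@H](CCC(C)=C)[C@]2(C)[C@H]1C(C)(OS(C)(=O)=O)CCC2=O
F2 | step 11 | C10=C11 unsaturated keto lactone | O=C1O[C@@H](CCC(C)=C)[C@]2(C)C1=C(C)CCC2=O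
F3 | step 11 | 10,11-epoxy keto lactone (oxygen on the face of C15) | O=C1O[C@@H](CCC(C)=C)[C@]2(C)[C@]13O[C@@]3(C)CCC2=O
F4 | step 21 | cis-fused lactol from 20 (anomers) | OC1O[C@@H](CCC(C)=C)[C@]2(C)[C@H]1[C@@](C)(O[Si](C)(C)C)CC[C@@H]2O[Si](C)(C)C(C)(C)C
F5 | step 21 | C10-epimerised hydroxy aldehyde | C=C(C)CC[C@H](O)[C@@]1(C)[C@@H](O[Si](C)(C)C(C)(C)C)CC[C@](C)(O[Si](C)(C)C)[C@@H]1C=O
F6 | step 21 | allylic diol (C9 epimers) | C=C(C)CC[C@H](O)[C@@]1(C)[C@@H](O[Si](C)(C)C(C)(C)C)CC[C@](C)(O[Si](C)(C)C)[C@@H]1C(O)/C(=C\CO[Si](c1ccccc1)(c1ccccc1)C(C)(C)C)[C@@H](C)CO[Si](C)(C)C(C)(C)C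
F7 | step 30 | relay triene | C=C(C)CC[C@H](OC(C)=O)[C@@]1(C)[C@@H](O)CC[C@](C)(O)[C@@H]1[C@H](OC(C)=O)[C@]2(O)[C@@H](C)C(=O)O[C@H]2/C=C/CCCC=C
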